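The decamer (rings A–J, lettered from the 2,4,6-trihydroxyphenoxy end) is disconnected at both ether bonds of ring G. In ring G the ether carbons C1 (to the oxygen on C4 of ring F) and C6 (to the oxygen on C1 of ring H) are each para to a hydroxylated carbon, C4 and C3. Carrying those two hydroxyls as formyl groups turns C1 and C6 into activated aryl fluorides. One flask then joins the permethylated A–F hexamer phenol, 4,5-difluoro-3-methoxyphthalaldehyde and the H–J trimer phenol by two successive fluoride displacements. Double Dakin oxidation and global demethylation finish; the same linchpin is used earlier for rings C, E and I.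

Key step: step 22

Remarks on the chemistry (assumptions)
- In 4,5-difluoro-3-methoxyphthalaldehyde one formyl group is ortho and the other meta to the methoxy oxygen. Phenol-directed ortho-formylation can place only the first, and a plain 2,3-difluorophenol has a single free ortho carbon. The second formyl carbon is therefore brought in as bromine, and the linchpin starts from 5-bromo-2,3-difluorophenol (assumed commercial, as are the three methoxyphenols).
- Numbering: in rings C, E, G and I, C1 is the ether carbon toward ring A, C6 the ether carbon toward ring J, and C3, C4, C5 bear oxygen.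
- All phenoxide steps are run in dry, degassed solvent under argon, because the 4-aryloxy-2,6-dimethoxyphenoxides are air-sensitive.

Step 1
Reactants: 1 5-bromo-2,3-difluorophenol
Product: 2 6-bromo-3,4-difluoro-2-hydroxybenzaldehyde
Conditions: MgCl2, Et3N, (CH2O)n, MeCN, reflux; aq. HCl
Reagents that add atoms: paraformaldehyde (formaldehyde), C=O
Why: The magnesium-mediated ortho-formylation of phenols (Casnati–Skattebøl reaction) formylates only ortho to the phenol oxygen, and the single free ortho carbon lies between OH and Br, so one regioisomer should form.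

Step 2
Reactants: 2 6-bromo-3,4-difluoro-2-hydroxybenzaldehyde
Product: 3 6-bromo-3,4-difluoro-2-methoxybenzaldehyde
Conditions: MeI, K2CO3, DMF, rt
Reagents that add atoms: iodomethane, CI
Why: Williamson O-methylation of the chelated, weakly nucleophilic phenoxide should be much faster at room temperature than its attack on the fluoride para to the formyl group of another molecule.

Step 3
Reactants: 3 6-bromo-3,4-difluoro-2-methoxybenzaldehyde
Product: 4 1-bromo-2-(dimethoxymethyl)-4,5-difluoro-3-methoxybenzene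
Conditions: HC(OMe)3, p-TsOH (cat.), MeOH, 60 °C
Reagents that add atoms: trimethyl orthoformate, COC(OC)OC; methanol, CO
Why: Acid-catalysed acetalisation driven by the orthoformate masks the aldehyde for the organomagnesium step, and no nucleophile able to displace fluoride is present.

Step 4
Reactants: 4 1-bromo-2-(dimethoxymethyl)-4,5-difluoro-3-methoxybenzene
Product: 7 4,5-difluoro-3-methoxyphthalaldehyde, via arylmagnesium chloride 5 (not isolated), via acetal aldehyde 6 (not isolated)
Conditions: i-PrMgCl·LiCl, THF, −15 °C; DMF, −15 °C → rt; 2 M HCl, rt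
Reagents that add atoms: N,N-dimethylformamide, CN(C)C=O; water, O
Why: Bromine–magnesium exchange on the electron-poor aryl bromide gives an arylmagnesium with no ortho halogen (so no aryne pathway), DMF formylates it (Bouveault aldehyde synthesis), and aqueous acid cleaves the aminal and the acetal.

Step 5
Reactants: 7 4,5-difluoro-3-methoxyphthalaldehyde; 8 4-bromo-2,6-dimethoxyphenol
Product: 9 bromo fluoro dialdehyde [5-(4-bromo-2,6-dimethoxyphenoxy)-4-fluoro-3-methoxyphthalaldehyde]
Conditions: Cs2CO3, DMF, 4 Å MS, 0 °C → rt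
Reagents that add atoms: none
Why: Nucleophilic aromatic substitution (addition–elimination): one equivalent of the hindered 2,6-dimethoxyphenoxide should take the fluoride flanked by CH and para to the C4 formyl group (future C1 of rings E and I), with the aryl bromide inert. The product is isolated so that the site of substitution can be confirmed before the batch is divided between steps 6 and 12.

Step 6
Reactants: 9 bromo fluoro dialdehyde; 10 3,4,5-trimethoxyphenol
Product: 11 bromo H–I–J trimer dialdehyde [5-(4-bromo-2,6-dimethoxyphenoxy)-3-methoxy-4-(3,4,5-trimethoxyphenoxy)phthalaldehyde]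
Conditions: Cs2CO3, DMF, 4 Å MS, 70 °C
Reagents that add atoms: none
Why: Second nucleophilic aromatic substitution completing ring I: the slim 3,4,5-trimethoxyphenoxide should displace the remaining fluoride at C6, which is para to the C3 formyl group, on warming.

Step 7
Reactants: 11 bromo H–I–J trimer dialdehyde
Product: 13 bromo trimer catechol [5-(4-bromo-2,6-dimethoxyphenoxy)-3-methoxy-4-(3,4,5-trimethoxyphenoxy)benzene-1,2-diol], via trimer diformate 12 (not isolated)
Conditions: mCPBA, CH2Cl2, 0 °C → rt; then K2CO3, MeOH, 0 °C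
Reagents that add atoms: mCPBA (3-chloroperoxybenzoic acid), OOC(=O)c1cccc(Cl)c1
Why: Dakin-type Baeyer–Villiger oxidation: each formyl-bearing carbon is para to an aryloxy donor, so the aryl group should migrate in the Criegee intermediate to give the diformate, which methanolysis cleaves to the catechol.

Step 8
Reactants: 13 bromo trimer catechol
Product: 14 permethylated bromo trimer [5-bromo-1,3-dimethoxy-2-[3,4,5-trimethoxy-2-(3,4,5-trimethoxyphenoxy)phenoxy]benzene]
Conditions: MeI, K2CO3, DMF, rt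
Reagents that add atoms: iodomethane, CI
Why: Williamson methylation of both catechol hydroxyls fixes the C3 and C4 oxygens of ring I as methyl ethers and removes the air-sensitive catechol.

Step 9
Reactants: 14 permethylated bromo trimer
Product: 15 H–J trimer phenol [3,5-dimethoxy-4-[3,4,5-trimethoxy-2-(3,4,5-trimethoxyphenoxy)phenoxy]phenol]
Conditions: Pd2(dba)3 (cat.), tBuXPhos (cat.), KOH, 1,4-dioxane/H2O, 100 °C; aq. HCl
Reagents that add atoms: potassium hydroxide, [K+].[OH-]
Why: Palladium-catalysed hydroxylation of the aryl bromide (oxidative addition to zerovalent palladium, bromide–hydroxide exchange, reductive elimination promoted by the bulky biaryl phosphine) should unmask the C1 hydroxyl of ring H at an unhindered carbon, with methyl and diaryl ethers inert to KOH.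

Step 10
Reactants: 8 4-bromo-2,6-dimethoxyphenol
Product: 16 2-(benzyloxy)-5-bromo-1,3-dimethoxybenzene
Conditions: BnBr, K2CO3, DMF, 60 °C
Reagents that add atoms: benzyl bromide, BrCc1ccccc1
Why: Williamson benzylation protects the hindered hydroxyl with a group that is later removed by hydrogenolysis without touching methyl or diaryl ethers.

Step 11
Reactants: 16 2-(benzyloxy)-5-bromo-1,3-dimethoxybenzene
Product: 17 4-(benzyloxy)-3,5-dimethoxyphenol
Conditions: Pd2(dba)3 (cat.), tBuXPhos (cat.), KOH, 1,4-dioxane/H2O, 100 °C; aq. HCl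
Reagents that add atoms: potassium hydroxide, [K+].[OH-]
Why: The same palladium-catalysed bromide-to-hydroxyl exchange as in step 9 should give the unhindered ring F phenol, the benzyl ether being stable to aqueous base.

Step 12
Reactants: 9 bromo fluoro dialdehyde; 17 4-(benzyloxy)-3,5-dimethoxyphenol
Product: 18 bromo D–E–F trimer dialdehyde [4-[4-(benzyloxy)-3,5-dimethoxyphenoxy]-5-(4-bromo-2,6-dimethoxyphenoxy)-3-methoxyphthalaldehyde]
Conditions: Cs2CO3, DMF, 4 Å MS, 70 °C
Reagents that add atoms: none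
Why: Nucleophilic aromatic substitution as in step 6 completes ring E: the 4-bromo-2,6-dimethoxyphenoxy group already on C1 serves as ring D, and the unhindered ring F phenoxide should displace the fluoride at C6, para to the C3 formyl group.

Step 13
Reactants: 18 bromo D–E–F trimer dialdehyde
Product: 20 bromo D–E–F catechol [4-[4-(benzyloxy)-3,5-dimethoxyphenoxy]-5-(4-bromo-2,6-dimethoxyphenoxy)-3-methoxybenzene-1,2-diol], via benzyl trimer diformate 19 (not isolated)
Conditions: mCPBA, CH2Cl2, 0 °C → rt; then K2CO3, MeOH, 0 °C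
Reagents that add atoms: mCPBA (3-chloroperoxybenzoic acid), OOC(=O)c1cccc(Cl)c1
Why: Dakin-type Baeyer–Villiger oxidation as in step 7 should convert both formyl groups of ring E into hydroxyls, the benzyl ether being inert to peracid and carbonate.

Step 14
Reactants: 20 bromo D–E–F catechol
Product: 21 permethylated bromo D–E–F trimer benzyl ether [2-[2-[4-(benzyloxy)-3,5-dimethoxyphenoxy]-3,4,5-trimethoxyphenoxy]-5-bromo-1,3-dimethoxybenzene]
Conditions: MeI, K2CO3, DMF, rt
Reagents that add atoms: iodomethane, CI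
Why: Williamson methylation caps the two new hydroxyls of ring E.

Step 15
Reactants: 21 permethylated bromo D–E–F trimer benzyl ether
Product: 22 D–F trimer phenol [4-[2-[4-(benzyloxy)-3,5-dimethoxyphenoxy]-3,4,5-trimethoxyphenoxy]-3,5-dimethoxyphenol]
Conditions: Pd2(dba)3 (cat.), tBuXPhos (cat.), KOH, 1,4-dioxane/H2O, 100 °C; aq. HCl
Reagents that add atoms: potassium hydroxide, [K+].[OH-]
Why: Palladium-catalysed hydroxylation as in step 9 should turn the ring D bromide into the unhindered C1 hydroxyl.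

Step 16
Reactants: 23 2,4,6-trimethoxyphenol; 16 2-(benzyloxy)-5-bromo-1,3-dimethoxybenzene
Product: 24 A–B benzyl ether [2-(benzyloxy)-1,3-dimethoxy-5-(2,4,6-trimethoxyphenoxy)benzene]
Conditions: CuI (cat.), picolinic acid (cat.), K3PO4, DMSO, 100 °C
Reagents that add atoms: none
Why: Ullmann diaryl ether synthesis: the picolinate-ligated copper phenoxide should couple the di-ortho-substituted phenol with an aryl bromide whose C–Br carbon is flanked only by CH.

Step 17
Reactants: 24 A–B benzyl ether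
Product: 25 A–B phenol [2,6-dimethoxy-4-(2,4,6-trimethoxyphenoxy)phenol]
Conditions: H2 (1 atm), Pd/C, EtOAc/MeOH, rt
Reagents that add atoms: none
Why: Catalytic hydrogenolysis cleaves only the benzylic C–O bond and should release the hindered C4 hydroxyl of ring B.

Step 18
Reactants: 25 A–B phenol; 7 4,5-difluoro-3-methoxyphthalaldehyde; 22 D–F trimer phenol
Product: 27 benzyl-protected A–F hexamer dialdehyde (formyl groups on C3 and C4 of ring C; benzyl on the C4 oxygen of ring F), via A–B–C fluoro dialdehyde 26 (not isolated)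
Conditions: 25, Cs2CO3, DMF, 4 Å MS, 0 °C → rt; then 22, Cs2CO3, 75 °C
Reagents that add atoms: none
Why: Sequential nucleophilic aromatic substitution as in steps 5 and 6 builds ring C, the hindered ring B phenoxide entering at C1 and the unhindered ring D phenoxide of the trimer at C6.

Step 19
Reactants: 27 benzyl-protected A–F hexamer dialdehyde
Product: 29 hexamer catechol (hydroxyls on C3 and C4 of ring C), via hexamer diformate 28 (not isolated)
Conditions: mCPBA, CH2Cl2, 0 °C → rt; then K2CO3, MeOH, 0 °C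
Reagents that add atoms: mCPBA (3-chloroperoxybenzoic acid), OOC(=O)c1cccc(Cl)c1
Why: Dakin-type Baeyer–Villiger oxidation as in step 7; a small excess of peracid at low temperature should keep the electron-rich ring A from electrophilic oxidation.

Step 20
Reactants: 29 hexamer catechol
Product: 30 permethylated A–F hexamer benzyl ether
Conditions: MeI, K2CO3, DMF, rt
Reagents that add atoms: iodomethane, CI
Why: Williamson methylation caps the two new hydroxyls of ring C.

Step 21
Reactants: 30 permethylated A–F hexamer benzyl ether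
Product: 31 permethylated A–F hexamer phenol (free hydroxyl on C4 of ring F)
Conditions: H2 (1 atm), Pd/C, EtOAc/MeOH, rt
Reagents that add atoms: none
Why: Hydrogenolysis of the single benzyl ether should release the hindered ring F hydroxyl, no other group in the molecule being reducible.

Step 22
Reactants: 31 permethylated A–F hexamer phenol; 7 4,5-difluoro-3-methoxyphthalaldehyde; 15 H–J trimer phenol
Product: 33 permethylated decamer dialdehyde (formyl groups on C3 and C4 of ring G), via heptamer fluoro dialdehyde 32 (not isolated)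
Conditions: 31, Cs2CO3, DMF, 4 Å MS, 0 °C → rt; then 15, Cs2CO3, 80 °C
Reagents that add atoms: none
Why: Each substitution is an addition–elimination in which the phenoxide adds to the fluorinated carbon to give a Meisenheimer anion stabilised by the para formyl group (the C4 formyl for attack at C1, the C3 formyl for attack at C6), and fluoride then leaves. The closest known reaction type is phenoxide substitution of para-formyl aryl fluorides, used with two nucleophiles in turn as on dihaloarenes bearing two acceptors, and it is rehearsed in steps 5, 6, 12 and 18. No ring is closed and no stereocentre is formed. The selectivity needed is that the hindered 2,6-dimethoxyphenoxide of ring F attacks C1 only: C1 is flanked by C2–H and is meta to the C5 methoxy group, whereas C6 is ortho to that donor and more crowded, and one equivalent of hexamer at low temperature should suppress double substitution. After the first substitution the new aryloxy group is meta to the C3 formyl group, so C6 should stay electrophilic enough for the unhindered ring H phenoxide on warming. Dry carbonate under argon should avoid hydroxide-induced Cannizzaro reaction of the dialdehyde and aerial oxidation of the electron-rich phenoxides.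

Step 23
Reactants: 33 permethylated decamer dialdehyde
Product: 35 decamer catechol (free hydroxyls on C3 and C4 of ring G; 24 methyl ethers), via decamer diformate 34 (not isolated)
Conditions: mCPBA, CH2Cl2, 0 °C → rt; then K2CO3, MeOH, 0 °C; aq. NH4Cl
Reagents that add atoms: mCPBA (3-chloroperoxybenzoic acid), OOC(=O)c1cccc(Cl)c1
Why: Double Dakin-type Baeyer–Villiger oxidation: both formyl carbons of ring G are para to aryloxy donors (C4 also has an ortho methoxy group), so aryl migration should give the diformate, which methanolysis cleaves to the C3 and C4 hydroxyls.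

Step 24
Reactants: 35 decamer catechol
Product: 36 target decamer CNP0255890.0 (26 free hydroxyls)
Conditions: BBr3 (excess), CH2Cl2, −78 °C → rt; H2O, 0 °C
Reagents that add atoms: none
Why: Lewis acid-mediated aryl methyl ether cleavage: BBr3 binds each methoxy oxygen and bromide removes the methyl group as MeBr, while the diaryl ether bonds, which offer no carbon open to bromide attack, should survive.

Compound list
1 | 5-bromo-2,3-difluorophenol | Oc1cc(Br)cc(F)c1F | starting material
2 | 6-bromo-3,4-difluoro-2-hydroxybenzaldehyde | Oc1c(F)c(F)cc(Br)c1C=O | intermediate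
3 | 6-bromo-3,4-difluoro-2-methoxybenzaldehyde | COc1c(F)c(F)cc(Br)c1C=O | intermediate
4 | 1-bromo-2-(dimethoxymethyl)-4,5-difluoro-3-methoxybenzene | COC(OC)c1c(Br)cc(F)c(F)c1OC | intermediate
5 | [2-(dimethoxymethyl)-4,5-difluoro-3-methoxyphenyl]magnesium chloride | COC(OC)c1c([Mg]Cl)cc(F)c(F)c1OC | intermediate
6 | 2-(dimethoxymethyl)-4,5-difluoro-3-methoxybenzaldehyde | COC(OC)c1c(C=O)cc(F)c(F)c1OC | intermediate
7 | 4,5-difluoro-3-methoxyphthalaldehyde (linchpin) | COc1c(F)c(F)cc(C=O)c1C=O | intermediate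
8 | 4-bromo-2,6-dimethoxyphenol | COc1cc(Br)cc(OC)c1O | starting material
9 | bromo fluoro dialdehyde, 5-(4-bromo-2,6-dimethoxyphenoxy)-4-fluoro-3-methoxyphthalaldehyde | COc1cc(Br)cc(OC)c1Oc1cc(C=O)c(C=O)c(OC)c1F | intermediate
10 | 3,4,5-trimethoxyphenol | COc1cc(O)cc(OC)c1OC | starting material
11 | 5-(4-bromo-2,6-dimethoxyphenoxy)-3-methoxy-4-(3,4,5-trimethoxyphenoxy)phthalaldehyde | COc1cc(Br)cc(OC)c1Oc1cc(C=O)c(C=O)c(OC)c1Oc1cc(OC)c(OC)c(OC)c1 | intermediate
12 | 5-(4-bromo-2,6-dimethoxyphenoxy)-3-methoxy-4-(3,4,5-trimethoxyphenoxy)-1,2-phenylene diformate | COc1cc(Br)cc(OC)c1Oc1cc(OC=O)c(OC=O)c(OC)c1Oc1cc(OC)c(OC)c(OC)c1 | intermediate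
13 | 5-(4-bromo-2,6-dimethoxyphenoxy)-3-methoxy-4-(3,4,5-trimethoxyphenoxy)benzene-1,2-diol | COc1cc(Br)cc(OC)c1Oc1cc(O)c(O)c(OC)c1Oc1cc(OC)c(OC)c(OC)c1 | intermediate
14 | 5-bromo-1,3-dimethoxy-2-[3,4,5-trimethoxy-2-(3,4,5-trimethoxyphenoxy)phenoxy]benzene | COc1cc(Br)cc(OC)c1Oc1cc(OC)c(OC)c(OC)c1Oc1cc(OC)c(OC)c(OC)c1 | intermediate
15 | H–J trimer phenol, 3,5-dimethoxy-4-[3,4,5-trimethoxy-2-(3,4,5-trimethoxyphenoxy)phenoxy]phenol | COc1cc(O)cc(OC)c1Oc1cc(OC)c(OC)c(OC)c1Oc1cc(OC)c(OC)c(OC)c1 | intermediate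
16 | 2-(benzyloxy)-5-bromo-1,3-dimethoxybenzene | COc1cc(Br)cc(OC)c1OCc1ccccc1 | intermediate
17 | 4-(benzyloxy)-3,5-dimethoxyphenol | COc1cc(O)cc(OC)c1OCc1ccccc1 | intermediate
18 | 4-[4-(benzyloxy)-3,5-dimethoxyphenoxy]-5-(4-bromo-2,6-dimethoxyphenoxy)-3-methoxyphthalaldehyde | COc1cc(Br)cc(OC)c1Oc1cc(C=O)c(C=O)c(OC)c1Oc1cc(OC)c(OCc2ccccc2)c(OC)c1 | intermediate
19 | 4-[4-(benzyloxy)-3,5-dimethoxyphenoxy]-5-(4-bromo-2,6-dimethoxyphenoxy)-3-methoxy-1,2-phenylene diformate | COc1cc(Br)cc(OC)c1Oc1cc(OC=O)c(OC=O)c(OC)c1Oc1cc(OC)c(OCc2ccccc2)c(OC)c1 | intermediate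
20 | 4-[4-(benzyloxy)-3,5-dimethoxyphenoxy]-5-(4-bromo-2,6-dimethoxyphenoxy)-3-methoxybenzene-1,2-diol | COc1cc(Br)cc(OC)c1Oc1cc(O)c(O)c(OC)c1Oc1cc(OC)c(OCc2ccccc2)c(OC)c1 | intermediate
21 | 2-[2-[4-(benzyloxy)-3,5-dimethoxyphenoxy]-3,4,5-trimethoxyphenoxy]-5-bromo-1,3-dimethoxybenzene | COc1cc(Br)cc(OC)c1Oc1cc(OC)c(OC)c(OC)c1Oc1cc(OC)c(OCc2ccccc2)c(OC)c1 | intermediate
22 | D–F trimer phenol, 4-[2-[4-(benzyloxy)-3,5-dimethoxyphenoxy]-3,4,5-trimethoxyphenoxy]-3,5-dimethoxyphenol | COc1cc(O)cc(OC)c1Oc1cc(OC)c(OC)c(OC)c1Oc1cc(OC)c(OCc2ccccc2)c(OC)c1 | intermediate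
23 | 2,4,6-trimethoxyphenol | COc1cc(OC)c(O)c(OC)c1 | starting material
24 | 2-(benzyloxy)-1,3-dimethoxy-5-(2,4,6-trimethoxyphenoxy)benzene | COc1cc(OC)c(Oc2cc(OC)c(OCc3ccccc3)c(OC)c2)c(OC)c1 | intermediate
25 | A–B phenol, 2,6-dimethoxy-4-(2,4,6-trimethoxyphenoxy)phenol | COc1cc(OC)c(Oc2cc(OC)c(O)c(OC)c2)c(OC)c1 | intermediate
26 | 5-[2,6-dimethoxy-4-(2,4,6-trimethoxyphenoxy)phenoxy]-4-fluoro-3-methoxyphthalaldehyde | COc1cc(OC)c(Oc2cc(OC)c(Oc3cc(C=O)c(C=O)c(OC)c3F)c(OC)c2)c(OC)c1 | intermediate
27 | benzyl-protected A–F hexamer dialdehyde (CHO on C3 and C4 of ring C, OBn on C4 of ring F) | COc1cc(OC)c(Oc2cc(OC)c(Oc3cc(C=O)c(C=O)c(OC)c3Oc3cc(OC)c(Oc4cc(OC)c(OC)c(OC)c4Oc4cc(OC)c(OCc5ccccc5)c(OC)c4)c(OC)c3)c(OC)c2)c(OC)c1 | intermediate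
28 | hexamer diformate (formate esters on C3 and C4 of ring C) | COc1cc(OC)c(Oc2cc(OC)c(Oc3cc(OC=O)c(OC=O)c(OC)c3Oc3cc(OC)c(Oc4cc(OC)c(OC)c(OC)c4Oc4cc(OC)c(OCc5ccccc5)c(OC)c4)c(OC)c3)c(OC)c2)c(OC)c1 | intermediate
29 | hexamer catechol (OH on C3 and C4 of ring C) | COc1cc(OC)c(Oc2cc(OC)c(Oc3cc(O)c(O)c(OC)c3Oc3cc(OC)c(Oc4cc(OC)c(OC)c(OC)c4Oc4cc(OC)c(OCc5ccccc5)c(OC)c4)c(OC)c3)c(OC)c2)c(OC)c1 | intermediate
30 | permethylated A–F hexamer benzyl ether | COc1cc(OC)c(Oc2cc(OC)c(Oc3cc(OC)c(OC)c(OC)c3Oc3cc(OC)c(Oc4cc(OC)c(OC)c(OC)c4Oc4cc(OC)c(OCc5ccccc5)c(OC)c4)c(OC)c3)c(OC)c2)c(OC)c1 | intermediate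
31 | permethylated A–F hexamer phenol (OH on C4 of ring F) | COc1cc(OC)c(Oc2cc(OC)c(Oc3cc(OC)c(OC)c(OC)c3Oc3cc(OC)c(Oc4cc(OC)c(OC)c(OC)c4Oc4cc(OC)c(O)c(OC)c4)c(OC)c3)c(OC)c2)c(OC)c1 | intermediate
32 | heptamer fluoro dialdehyde (ring G: C1 O–ring F, C3 and C4 CHO, C5 OMe, C6 F) | COc1cc(OC)c(Oc2cc(OC)c(Oc3cc(OC)c(OC)c(OC)c3Oc3cc(OC)c(Oc4cc(OC)c(OC)c(OC)c4Oc4cc(OC)c(Oc5cc(C=O)c(C=O)c(OC)c5F)c(OC)c4)c(OC)c3)c(OC)c2)c(OC)c1 | intermediate
33 | permethylated decamer dialdehyde (CHO on C3 and C4 of ring G) | COc1cc(OC)c(Oc2cc(OC)c(Oc3cc(OC)c(OC)c(OC)c3Oc3cc(OC)c(Oc4cc(OC)c(OC)c(OC)c4Oc4cc(OC)c(Oc5cc(C=O)c(C=O)c(OC)c5Oc5cc(OC)c(Oc6cc(OC)c(OC)c(OC)c6Oc6cc(OC)c(OC)c(OC)c6)c(OC)c5)c(OC)c4)c(OC)c3)c(OC)c2)c(OC)c1 | intermediate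
34 | decamer diformate (formate esters on C3 and C4 of ring G) | COc1cc(OC)c(Oc2cc(OC)c(Oc3cc(OC)c(OC)c(OC)c3Oc3cc(OC)c(Oc4cc(OC)c(OC)c(OC)c4Oc4cc(OC)c(Oc5cc(OC=O)c(OC=O)c(OC)c5Oc5cc(OC)c(Oc6cc(OC)c(OC)c(OC)c6Oc6cc(OC)c(OC)c(OC)c6)c(OC)c5)c(OC)c4)c(OC)c3)c(OC)c2)c(OC)c1 | intermediate
35 | decamer catechol (OH on C3 and C4 of ring G, all other oxygens methylated) | COc1cc(OC)c(Oc2cc(OC)c(Oc3cc(OC)c(OC)c(OC)c3Oc3cc(OC)c(Oc4cc(OC)c(OC)c(OC)c4Oc4cc(OC)c(Oc5cc(O)c(O)c(OC)c5Oc5cc(OC)c(Oc6cc(OC)c(OC)c(OC)c6Oc6cc(OC)c(OC)c(OC)c6)c(OC)c5)c(OC)c4)c(OC)c3)c(OC)c2)c(OC)c1 | intermediate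
36 | CNP0255890.0, fully hydroxylated A–J decamer | Oc1cc(O)c(Oc2cc(O)c(Oc3cc(O)c(O)c(O)c3Oc3cc(O)c(Oc4cc(O)c(O)c(O)c4Oc4cc(O)c(Oc5cc(O)c(O)c(O)c5Oc5cc(O)c(Oc6cc(O)c(O)c(O)c6Oc6cc(O)c(O)c(O)c6)c(O)c5)c(O)c4)c(O)c3)c(O)c2)c(O)c1 | target

Total step count: 24. Longest linear sequence: 16 steps (steps 1–5, 12–15, 18–24).

Steps most likely to fail

Step 22. What may go wrong: the first displacement spreads over both fluorides, or the second displacement at the crowded C6 is so slow that the dialdehyde degrades under base. The fallback sets out from 4 and 15 and returns at 33. The exchange/formylation of step 4 is quenched with aqueous NH4Cl in place of HCl so that acetal aldehyde 6 is isolated. In 6 only the C3 formyl group of ring G is free, so only the C6 fluoride is activated. Trimer phenol 15 with Cs2CO3 in DMF should give tetramer acetal aldehyde F1. Aqueous HCl in THF should then unmask the C4 formyl group to give tetramer fluoro dialdehyde F2. The phenoxide of 31 (Cs2CO3, DMF, 80 °C) should then displace the remaining C1 fluoride, which is para to the C4 formyl group and flanked by C2–H, giving 33. The order of bond formation is reversed and the regiochemistry is set by protection rather than by intrinsic bias.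

Step 23. What may go wrong: hydride migration instead of aryl migration at the second formyl group, stalling after one oxidation, or attack of excess peracid on the electron-rich rings. The fallback sets out from 33 and returns at 35. One equivalent of mCPBA at 0 °C should oxidise the more electron-rich C4 formyl group (ortho methoxy, para aryloxy) to decamer formate aldehyde F3. Methanolysis with K2CO3 in MeOH should give decamer hydroxy aldehyde F4; the regioisomeric hydroxy aldehyde would converge. F4 is an ortho-hydroxybenzaldehyde, so the classical Dakin oxidation with H2O2 and NaOH in degassed THF/H2O should complete the conversion to 35. There the phenoxide drives aryl migration and no peracid is present.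

Step 24. What may go wrong: incomplete cleavage of the 24 methyl ethers, and oxidative degradation of the free polyphenol during work-up and chromatography. The fallback sets out from 35 and returns at 36. After the BBr3 treatment the crude product is not purified but acetylated (Ac2O, pyridine, DMAP) to hexacosaacetate F5. F5 should be stable and separable on silica, and partly methylated fractions can be returned to BBr3. Acid-catalysed methanolysis of F5 (anhydrous HCl in MeOH, cat., 40 °C, argon) should then release 36 without exposing it to base or air.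

Further compounds
F1 | step 22 | tetramer acetal aldehyde (ring G: C1 F, C3 CHO, C4 CH(OMe)2, C5 OMe, C6 O–ring H of the H–J trimer) | COC(OC)c1c(C=O)cc(F)c(Oc2cc(OC)c(Oc3cc(OC)c(OC)c(OC)c3Oc3cc(OC)c(OC)c(OC)c3)c(OC)c2)c1OC
F2 | step 22 | tetramer fluoro dialdehyde (ring G: C1 F, C3 and C4 CHO, C5 OMe, C6 O–ring H) | O=Cc1cc(F)c(Oc2cc(OC)c(Oc3cc(OC)c(OC)c(OC)c3Oc3cc(OC)c(OC)c(OC)c3)c(OC)c2)c(OC)c1C=O
F3 | step 23 | decamer formate aldehyde (ring G: C3 CHO, C4 OCHO) | COc1cc(OC)c(Oc2cc(OC)c(Oc3cc(OC)c(OC)c(OC)c3Oc3cc(OC)c(Oc4cc(OC)c(OC)c(OC)c4Oc4cc(OC)c(Oc5cc(C=O)c(OC=O)c(OC)c5Oc5cc(OC)c(Oc6cc(OC)c(OC)c(OC)c6Oc6cc(OC)c(OC)c(OC)c6)c(OC)c5)c(OC)c4)c(OC)c3)c(OC)c2)c(OC)c1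
F4 | step 23 | decamer hydroxy aldehyde (ring G: C3 CHO, C4 OH) | COc1cc(OC)c(Oc2cc(OC)c(Oc3cc(OC)c(OC)c(OC)c3Oc3cc(OC)c(Oc4cc(OC)c(OC)c(OC)c4Oc4cc(OC)c(Oc5cc(C=O)c(O)c(OC)c5Oc5cc(OC)c(Oc6cc(OC)c(OC)c(OC)c6Oc6cc(OC)c(OC)c(OC)c6)c(OC)c5)c(OC)c4)c(OC)c3)c(OC)c2)c(OC)c1
F5 | step 24 | hexacosaacetate of the target decamer | CC(=O)Oc1cc(OC(C)=O)c(Oc2cc(OC(C)=O)c(Oc3cc(OC(C)=O)c(OC(C)=O)c(OC(C)=O)c3Oc3cc(OC(C)=O)c(Oc4cc(OC(C)=O)c(OC(C)=O)c(OC(C)=O)c4Oc4cc(OC(C)=O)c(Oc5cc(OC(C)=O)c(OC(C)=O)c(OC(C)=O)c5Oc5cc(OC(C)=O)c(Oc6cc(OC(C)=O)c(OC(C)=O)c(OC(C)=O)c6Oc6cc(OC(C)=O)c(OC(C)=O)c(OC(C)=O)c6)c(OC(C)=O)c5)c(OC(C)=O)c4)c(OC(C)=O)c3)c(OC(C)=O)c2)c(OC(C)=O)c1
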